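**Retrosynthetic overview**

1. The 11-membered ring is closed last, by an intramolecular Nozaki–Hiyama–Kishi coupling between an aldehyde on the cyclopentane and an (E)-vinyl iodide at the end of the side chain; oxidation and methylenation then give the exocyclic diene.
2. The side chain (methyl stereocenter from (R)-3-bromo-2-methylpropan-1-ol) is added as a Grignard reagent to a tetrasubstituted cyclohexene carbaldehyde, itself made from the ring ketone by formylation, O-alkylation, MeLi addition and acid (alkylative carbonyl transposition).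
3. The cyclopentane is cut across its CH2–CH2 bond and its CH–CH bond: a SmI2-catalysed radical-relay [3+2] union of a ring-fused cyclopropyl ketone with a terminal alkyne, followed by hydrogenation from the convex face.
4. Enabling feature: the ring-fusion CH, the methyl-bearing quaternary carbon and the adjacent cyclopentane CH2 sit α, β and on-β to the cyclohexene carbon that carries the vinylic methyl; with that carbon as a ketone, the three atoms are a cyclopropane fused to the six-membered ring (a 6-methylbicyclo[4.1.0]heptan-2-one) whose external bond opens to a primary radical plus an enolate.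
5. The six-membered ring and its trans-diol come from (−)-quinic acid; ring order: six-membered (chiral pool) → cyclopropane (temporary) → five-membered (key step) → eleven-membered.

Key step: step 10

Remark: the silyl propargyl ether, the bromo alcohol, LiC≡CSiMe3 (THF solution) and Cp2Ti(μ-Cl)(μ-CH2)AlMe2 (Tebbe reagent, toluene solution) are taken as purchased; BDA = butane-2,3-diacetal, "O–C4/O–C5" are the two diol oxygens in the numbering of the ring named in each entry.

**Route**

Step 1
Reactants: 1 (−)-quinic acid
Product: 2 BDA-protected methyl quinate (methyl ester; trans-4,5-diol bridged as the butane-2,3-diacetal; 1-OH and 3-OH free)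
Conditions: butane-2,3-dione, HC(OMe)3, MeOH, CSA (cat.), reflux
Reagents that add atoms: butane-2,3-dione CC(=O)C(C)=O; methanol CO
Why: Fischer esterification and butane-2,3-diacetal formation under thermodynamic control select the trans-diequatorial diol, and the anomeric effect puts both new OMe groups axial, which fixes the two acetal stereocenters (both S).

Step 2
Reactants: 2 BDA-protected methyl quinate
Product: 3 BDA-protected triol (CO2Me reduced to CH2OH)
Conditions: NaBH4, MeOH, 0 °C → rt
Reagents that add atoms: none
Why: Hydride reduction of an α-hydroxy ester, which NaBH4 reduces because of the neighbouring hydroxyl, touches no stereocenter.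

Step 3
Reactants: 3 BDA-protected triol
Product: 4 BDA-protected β-hydroxy ketone
Conditions: NaIO4, THF/H2O, rt
Reagents that add atoms: none
Why: Periodate glycol cleavage of the tertiary-OH/CH2OH pair gives the ring ketone and leaves the other centers untouched.

Step 4
Reactants: 4 BDA-protected β-hydroxy ketone
Product: 5 BDA-protected (4R,5R)-4,5-dihydroxycyclohex-2-en-1-one
Conditions: MsCl, Et3N, CH2Cl2, 0 °C
Reagents that add atoms: none
Why: Mesylation of the free β-hydroxyl and E1cB elimination give the conjugated enone, while the acetal oxygen on the other side is equatorial in the locked ring and is not expelled.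

Step 5
Reactants: 5 BDA-protected enone
Product: 6 3-methyl trimethylsilyl enol ether
Conditions: MeMgBr, CuBr·SMe2 (cat.), TMSCl, THF, −78 °C
Reagents that add atoms: methylmagnesium bromide C[Mg]Br; chlorotrimethylsilane C[Si](C)(C)Cl
Why: Copper-catalysed conjugate addition with in situ O-silylation fixes the enolate regiochemistry; axial attack should put the methyl cis to the neighbouring acetal oxygen, but this center is erased in step 6.

Step 6
Reactants: 6 3-methyl trimethylsilyl enol ether
Product: 7 BDA-protected (4R,5R)-4,5-dihydroxy-3-methylcyclohex-2-en-1-one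
Conditions: Pd(OAc)2 (1 equiv), MeCN, rt
Reagents that add atoms: none
Why: Saegusa–Ito oxidation (palladium enolate, β-hydride elimination) restores the enone, now with the β-methyl group.

Step 7
Reactants: 7 BDA-protected 3-methyl enone
Product: 8 (1S)-allylic alcohol (1-OH cis to O–C5, trans to O–C4)
Conditions: NaBH4, CeCl3·7H2O, MeOH, −78 °C
Reagents that add atoms: none
Why: Luche 1,2-reduction by axial hydride attack on the half-chair that the trans-fused acetal ring locks should give the pseudo-equatorial alcohol, which sets the carbinol center.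

Step 8
Reactants: 8 (1S)-allylic alcohol
Product: 9 cyclopropyl carbinol (6-methylbicyclo[4.1.0]heptan-2-ol; cyclopropane CH2 cis to 2-OH and O–C4, trans to O–C5)
Conditions: Et2Zn, CH2I2, CH2Cl2, 0 °C → rt
Reagents that add atoms: diiodomethane ICI
Why: In this hydroxyl-directed Simmons–Smith (Furukawa) cyclopropanation the zinc alkoxide delivers CH2 to its own alkene face, which sets the ring-fusion CH and the methyl-bearing quaternary carbon.

Step 9
Reactants: 9 cyclopropyl carbinol
Product: 10 cyclopropyl ketone (BDA-protected 6-methylbicyclo[4.1.0]heptan-2-one)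
Conditions: DMP, CH2Cl2, rt
Reagents that add atoms: none
Why: Dess–Martin oxidation of the secondary alcohol gives the cyclopropyl ketone without touching the acetal or the cyclopropane.

Step 10
Reactants: 10 cyclopropyl ketone; 11 tert-butyl(diphenyl)(prop-2-yn-1-yloxy)silane
Product: 12 cis-fused bicyclic enone (9-(silyloxymethyl)-6-methylbicyclo[4.3.0]non-8-en-2-one, BDA-protected)
Conditions: SmI2 (25 mol %), Sm metal (25 mol %), 11 (5 equiv), THF, 55 °C
Reagents that add atoms: none
Why: SmI2 reduces the ketone of 10 to a ketyl whose external cyclopropane bond (ring-fusion CH to cyclopropane CH2) lies parallel to the ketyl π orbital and breaks, giving a trivalent samarium enolate and a primary radical on the CH2 attached to the quaternary methyl carbon; this radical adds to the terminal carbon of 11 (first new bond, CH2–CH), the vinyl radical attacks the enolate carbon (second new bond, CH–C), and the new ketyl returns its electron to trivalent samarium, so the step is redox-neutral and SmI2 turns over. The closest known reaction type is the SmI2-catalysed radical-relay formal [3+2] cycloaddition of alkyl cyclopropyl ketones with alkynes, and the direction of ring opening is the one known from dissolving-metal reductions of bicyclo[4.1.0]heptan-2-ones. One ring, the cyclopentene, is closed, by 5-exo-trig attack of the vinyl radical on the enolate double bond. The only new stereocenter, the ring-fusion CH, is controlled by the tether: the two-atom chain hangs from the neighbouring quaternary carbon on the face that held the cyclopropane, so the bond can form only there and the hydrindane is cis-fused with the quaternary center unchanged. The step needs cleavage of the external and not the internal cyclopropane bond (secured by orbital overlap in the acetal-locked bicycle), addition at the unsubstituted alkyne carbon (secured by the terminal alkyne) and ring closure faster than 1,5-hydrogen transfer to the vinyl radical (closure onto the electron-rich enolate should be the faster process); 11 is used in excess because addition of the neopentyl-type radical to an unactivated alkyne is the slow link.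

Step 11
Reactants: 12 cis-fused bicyclic enone
Product: 13 saturated cis-hydrindanone (silyloxymethyl arm cis to the ketone carbon, its CH hydrogen cis to the ring-fusion hydrogen)
Conditions: H2 (1 atm), 5% Pt/C, EtOAc, rt
Reagents that add atoms: none
Why: Heterogeneous syn-hydrogenation should occur from the convex face of the cis-fused bicycle, because the concave face is covered by the six-membered ring, so hydrogen enters cis to the ring-fusion hydrogen and sets the carbon that later carries the macrocycle.

Step 12
Reactants: 13 saturated cis-hydrindanone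
Product: 14 hydroxymethylene ketone (Z-enol at the CH2 flank of the ketone)
Conditions: LiN(iPr)2, THF, −78 °C; CF3CH2OCHO, −78 °C; aq. HCl work-up
Reagents that add atoms: 2,2,2-trifluoroethyl formate O=COCC(F)(F)F
Why: Kinetic deprotonation at the CH2 flank and Claisen-type C-formylation at −78 °C avoid equilibration of the ring-fusion α-center and β-elimination of the acetal oxygen, and no new stereocenter is formed.

Step 13
Reactants: 14 hydroxymethylene ketone
Product: 15 isopropoxymethylene ketone
Conditions: 2-iodopropane, K2CO3, acetone, 50 °C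
Reagents that add atoms: 2-iodopropane CC(C)I
Why: O-alkylation of the vinylogous acid with a secondary iodide gives the vinylogous ester needed for carbonyl transposition (either alkene geometry serves).

Step 14
Reactants: 15 isopropoxymethylene ketone
Product: 17 diol enal (tetrasubstituted cyclohexene carbaldehyde, free trans-diol), via lithium alkoxide 16 (not isolated)
Conditions: MeLi, Et2O, −78 °C; then TFA/H2O (9:1), 0 °C → rt
Reagents that add atoms: methyllithium C[Li]; water O
Why: 1,2-Addition of MeLi to the vinylogous ester carbonyl followed by acid-promoted allylic transposition and hydrolysis (Stork–Danheiser-type alkylative carbonyl transposition) gives the β-methyl enal, the same acid removes the BDA group while the alkene is electron-poor, and the tertiary carbinol center is erased.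

Step 15
Reactants: 17 diol enal
Product: 18 mono-TBS enal (silyl ether on the allylic hydroxyl)
Conditions: TBSCl (1.1 equiv), imidazole, DMF, 0 °C
Reagents that add atoms: tert-butyldimethylsilyl chloride CC(C)(C)[Si](C)(C)Cl
Why: Silylation should take the allylic hydroxyl and leave the hydroxyl next to the quaternary carbon (steric differentiation), which marks the oxygen that stays free in the target.

Step 16
Reactants: 19 (R)-3-bromo-2-methylpropan-1-ol
Product: 20 (S)-2-methyl-5-(trimethylsilyl)pent-4-yn-1-ol
Conditions: LiC≡CSiMe3 (2.5 equiv), THF/DMPU, −78 °C → rt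
Reagents that add atoms: lithium (trimethylsilyl)acetylide [Li]C#C[Si](C)(C)C
Why: SN2 alkylation of the acetylide at the primary bromide (the first equivalent forms the alkoxide) does not involve the stereocenter.

Step 17
Reactants: 20 (S)-2-methyl-5-(trimethylsilyl)pent-4-yn-1-ol
Product: 21 (S)-(5-iodo-4-methylpent-1-yn-1-yl)trimethylsilane
Conditions: I2, PPh3, imidazole, CH2Cl2, 0 °C
Reagents that add atoms: iodine II
Why: Appel-type iodination of the primary alcohol proceeds at a carbon that is not stereogenic.

Step 18
Reactants: 18 mono-TBS enal; 21 (S)-(5-iodo-4-methylpent-1-yn-1-yl)trimethylsilane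
Product: 23 (S)-carbinol (side chain attached; new allylic hydroxyl plus the hydroxyl next to the quaternary carbon), via Grignard reagent 22 (not isolated)
Conditions: 21, Mg, Et2O, rt; 18, tBuMgCl (1.0 equiv), THF, −78 °C; then 22 (1.5 equiv), −78 → −40 °C
Reagents that add atoms: none
Why: Grignard 1,2-addition to the aldehyde (the free hydroxyl first becomes a magnesium alkoxide, which does not promote silyl migration) should occur on the s-trans enal from the face opposite the neighbouring silyloxy group and the silyloxymethyl arm (Felkin–Anh-type substrate control), giving the (S)-carbinol.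

Step 19
Reactants: 23 (S)-carbinol
Product: 24 diacetate
Conditions: Ac2O, DMAP, Et3N, CH2Cl2, rt → 40 °C
Reagents that add atoms: acetic anhydride CC(=O)OC(C)=O
Why: DMAP-catalysed acylation esterifies both free secondary hydroxyls with retention, placing the two acetates of the target while the third oxygen stays silylated.

Step 20
Reactants: 24 diacetate
Product: 25 terminal alkyne
Conditions: AgNO3 (10 mol %), acetone/H2O, rt
Reagents that add atoms: none
Why: Silver-catalysed protodesilylation of the alkynylsilane is near neutral and spares the acetates and both silyl ethers.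

Step 21
Reactants: 25 terminal alkyne
Product: 27 (E)-vinyl iodide, via alkenylzirconocene chloride 26 (not isolated)
Conditions: Cp2Zr(H)Cl, THF, 0 °C → rt; then I2, 0 °C
Reagents that add atoms: iodine II
Why: Hydrozirconation adds Zr–H syn with zirconium on the terminal carbon and iodinolysis proceeds with retention, which sets the E-alkene of the macrocycle.

Step 22
Reactants: 27 (E)-vinyl iodide
Product: 28 primary alcohol
Conditions: TBAF, AcOH (1:1), THF, 0 °C
Reagents that add atoms: none
Why: Buffered fluoride desilylation should cleave the unhindered primary TBDPS ether faster than the hindered secondary TBS ether, and the buffer protects the acetates.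

Step 23
Reactants: 28 primary alcohol
Product: 29 aldehyde
Conditions: DMP, CH2Cl2, 0 °C; used at once
Reagents that add atoms: none
Why: Dess–Martin oxidation is non-basic, so the α-stereocenter of the aldehyde, which is the less stable epimer, should be kept.

Step 24
Reactants: 29 aldehyde
Product: 30 macrocyclic allylic alcohol (11-membered ring closed; carbinol epimers)
Conditions: CrCl2 (10 equiv), NiCl2 (2 mol %), DMSO/THF, 0.002 M, rt
Reagents that add atoms: none
Why: In this intramolecular Nozaki–Hiyama–Kishi coupling zerovalent nickel inserts into the C–I bond, the alkenyl group passes to trivalent chromium and adds to the aldehyde under neutral conditions with the E geometry retained; both carbinol epimers converge in step 25.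

Step 25
Reactants: 30 macrocyclic allylic alcohol
Product: 31 macrocyclic enone
Conditions: DMP, CH2Cl2, rt
Reagents that add atoms: none
Why: Dess–Martin oxidation of the allylic alcohol removes the unselective carbinol center, and the α-center next to the new ketone is held by the bridging ring.

Step 26
Reactants: 31 macrocyclic enone
Product: 32 TBS ether of the target
Conditions: Cp2Ti(μ-Cl)(μ-CH2)AlMe2 (Tebbe reagent), pyridine, THF/toluene, −40 → 0 °C
Reagents that add atoms: Tebbe reagent Cp2Ti(μ-Cl)(μ-CH2)AlMe2 C[Al-]1(C)C[Ti](C2C=CC=C2)(C2C=CC=C2)[Cl+]1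
Why: Carbonyl methylenation by the titanium methylidene is non-basic and should take the ketone before the acetates at low temperature, giving the exocyclic diene.

Step 27
Reactants: 32 TBS ether of the target
Product: 33 target CNP0323842.1
Conditions: HF·pyridine, pyridine, THF, 0 °C → rt
Reagents that add atoms: none
Why: Acidic fluoride desilylation frees the allylic hydroxyl without the acetyl migration that basic fluoride could cause.

**Compound list**

1 | (−)-quinic acid, (1S,3R,4S,5R)-1,3,4,5-tetrahydroxycyclohexane-1-carboxylic acid | C1[C@](O)(C(=O)O)C[C@@H](O)[C@@H](O)[C@@H]1O | starting material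
2 | methyl quinate with the trans-4,5-diol bridged as butane-2,3-diacetal (both acetal carbons S, OMe axial); 1-OH and 3-OH free | C1[C@](O)(C(=O)OC)C[C@@H](O)[C@H]2O[C@](C)(OC)[C@@](C)(OC)O[C@H]12 | intermediate
3 | the 1-(hydroxymethyl) triol from 2 | C1[C@](O)(CO)C[C@@H](O)[C@H]2O[C@](C)(OC)[C@@](C)(OC)O[C@H]12 | intermediate
4 | BDA-protected 3,4,5-trihydroxycyclohexan-1-one with free 3-OH (cis to O–C4) | C1C(=O)C[C@@H](O)[C@H]2O[C@](C)(OC)[C@@](C)(OC)O[C@H]12 | intermediate
5 | BDA-protected (4R,5R)-4,5-dihydroxycyclohex-2-en-1-one | C1C(=O)C=C[C@H]2O[C@](C)(OC)[C@@](C)(OC)O[C@H]12 | intermediate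
6 | BDA-protected 4,5-dihydroxy-3-methyl-1-(trimethylsilyloxy)cyclohex-1-ene, methyl cis to O–C4 | C1C(O[Si](C)(C)C)=C[C@@H](C)[C@H]2O[C@](C)(OC)[C@@](C)(OC)O[C@H]12 | intermediate
7 | BDA-protected (4R,5R)-4,5-dihydroxy-3-methylcyclohex-2-en-1-one | C1C(=O)C=C(C)[C@H]2O[C@](C)(OC)[C@@](C)(OC)O[C@H]12 | intermediate
8 | BDA-protected (1S,4R,5R)-3-methylcyclohex-2-ene-1,4,5-triol, 1-OH free (cis to O–C5) | C1[C@H](O)C=C(C)[C@H]2O[C@](C)(OC)[C@@](C)(OC)O[C@H]12 | intermediate
9 | BDA-protected 6-methylbicyclo[4.1.0]heptane-2,4,5-triol, 2-OH free; cyclopropane CH2 cis to 2-OH and O–C4, trans to O–C5 | C1[C@H](O)[C@@H]2C[C@]2(C)[C@H]3O[C@](C)(OC)[C@@](C)(OC)O[C@H]13 | intermediate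
10 | BDA-protected 4,5-dihydroxy-6-methylbicyclo[4.1.0]heptan-2-one (same relative configuration as 9) | C1C(=O)[C@@H]2C[C@]2(C)[C@H]3O[C@](C)(OC)[C@@](C)(OC)O[C@H]13 | intermediate
11 | tert-butyl(diphenyl)(prop-2-yn-1-yloxy)silane | C#CCO[Si](c1ccccc1)(c1ccccc1)C(C)(C)C | starting material
12 | BDA-protected 9-[(tert-butyldiphenylsilyloxy)methyl]-4,5-dihydroxy-6-methylbicyclo[4.3.0]non-8-en-2-one, cis-fused (H-1, 6-CH3 and O–C5 on one face, O–C4 on the other) | C1C(=O)[C@@H]2C(CO[Si](c4ccccc4)(c5ccccc5)C(C)(C)C)=CC[C@]2(C)[C@H]3O[C@](C)(OC)[C@@](C)(OC)O[C@H]13 | intermediate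
13 | the 8,9-dihydro compound from 12; C9 arm cis to C2, H-9 cis to H-1 | C1C(=O)[C@@H]2[C@H](CO[Si](c4ccccc4)(c5ccccc5)C(C)(C)C)CC[C@]2(C)[C@H]3O[C@](C)(OC)[C@@](C)(OC)O[C@H]13 | intermediate
14 | 3-[(Z)-hydroxymethylene] derivative of 13 | O/C=C1\C(=O)[C@@H]2[C@H](CO[Si](c4ccccc4)(c5ccccc5)C(C)(C)C)CC[C@]2(C)[C@H]3O[C@](C)(OC)[C@@](C)(OC)O[C@H]13 | intermediate
15 | 3-[(E)-isopropoxymethylene] derivative of 13 | CC(C)O/C=C1/C(=O)[C@@H]2[C@H](CO[Si](c4ccccc4)(c5ccccc5)C(C)(C)C)CC[C@]2(C)[C@H]3O[C@](C)(OC)[C@@](C)(OC)O[C@H]13 | intermediate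
16 | lithium alkoxide of the 2-methyl tertiary carbinol from 15 (carbinol center unassigned) | CC(C)O/C=C1/C(C)([O-])[C@@H]2[C@H](CO[Si](c4ccccc4)(c5ccccc5)C(C)(C)C)CC[C@]2(C)[C@H]3O[C@](C)(OC)[C@@](C)(OC)O[C@H]13.[Li+] | intermediate
17 | (1R,3aS,4R,5R,7aS)-1-[(tert-butyldiphenylsilyloxy)methyl]-4,5-dihydroxy-3a,7-dimethyl-2,3,3a,4,5,7a-hexahydro-1H-indene-6-carbaldehyde | O=CC1=C(C)[C@@H]2[C@H](CO[Si](c4ccccc4)(c5ccccc5)C(C)(C)C)CC[C@]2(C)[C@@H](O)[C@@H]1O | intermediate
18 | the 5-O-tert-butyldimethylsilyl ether of 17 (4-OH free) | O=CC1=C(C)[C@@H]2[C@H](CO[Si](c4ccccc4)(c5ccccc5)C(C)(C)C)CC[C@]2(C)[C@@H](O)[C@@H]1O[Si](C)(C)C(C)(C)C | intermediate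
19 | (R)-3-bromo-2-methylpropan-1-ol | BrC[C@H](C)CO | starting material
20 | (S)-2-methyl-5-(trimethylsilyl)pent-4-yn-1-ol | C[Si](C)(C)C#CC[C@H](C)CO | intermediate
21 | (S)-(5-iodo-4-methylpent-1-yn-1-yl)trimethylsilane | C[Si](C)(C)C#CC[C@H](C)CI | intermediate
22 | (S)-[2-methyl-5-(trimethylsilyl)pent-4-yn-1-yl]magnesium iodide | C[Si](C)(C)C#CC[C@H](C)C[Mg]I | intermediate
23 | (1S,3S)-1-[indenyl residue of 18]-3-methyl-6-(trimethylsilyl)hex-5-yn-1-ol (aldehyde of 18 converted to the secondary carbinol carrying the chain) | C[Si](C)(C)C#CC[C@H](C)C[C@H](O)C1=C(C)[C@@H]2[C@H](CO[Si](c4ccccc4)(c5ccccc5)C(C)(C)C)CC[C@]2(C)[C@@H](O)[C@@H]1O[Si](C)(C)C(C)(C)C | intermediate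
24 | diacetate of 23 (chain carbinol and ring 4-OH acetylated) | C[Si](C)(C)C#CC[C@H](C)C[C@H](OC(C)=O)C1=C(C)[C@@H]2[C@H](CO[Si](c4ccccc4)(c5ccccc5)C(C)(C)C)CC[C@]2(C)[C@@H](OC(C)=O)[C@@H]1O[Si](C)(C)C(C)(C)C | intermediate
25 | terminal alkyne from 24 (C-silyl group removed) | C#CC[C@H](C)C[C@H](OC(C)=O)C1=C(C)[C@@H]2[C@H](CO[Si](c4ccccc4)(c5ccccc5)C(C)(C)C)CC[C@]2(C)[C@@H](OC(C)=O)[C@@H]1O[Si](C)(C)C(C)(C)C | intermediate
26 | (E)-alkenylzirconocene chloride from 25 | Cl[Zr](/C=C/C[C@H](C)C[C@H](OC(C)=O)C1=C(C)[C@@H]2[C@H](CO[Si](c4ccccc4)(c5ccccc5)C(C)(C)C)CC[C@]2(C)[C@@H](OC(C)=O)[C@@H]1O[Si](C)(C)C(C)(C)C)(C6C=CC=C6)C7C=CC=C7 | intermediate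
27 | (E)-vinyl iodide from 25 | I/C=C/C[C@H](C)C[C@H](OC(C)=O)C1=C(C)[C@@H]2[C@H](CO[Si](c4ccccc4)(c5ccccc5)C(C)(C)C)CC[C@]2(C)[C@@H](OC(C)=O)[C@@H]1O[Si](C)(C)C(C)(C)C | intermediate
28 | primary alcohol from 27 (TBDPS removed) | I/C=C/C[C@H](C)C[C@H](OC(C)=O)C1=C(C)[C@@H]2[C@H](CO)CC[C@]2(C)[C@@H](OC(C)=O)[C@@H]1O[Si](C)(C)C(C)(C)C | intermediate
29 | aldehyde from 28 | I/C=C/C[C@H](C)C[C@H](OC(C)=O)C1=C(C)[C@@H]2[C@H](C=O)CC[C@]2(C)[C@@H](OC(C)=O)[C@@H]1O[Si](C)(C)C(C)(C)C | intermediate
30 | tricyclic allylic alcohol: 11-membered ring closed between the former aldehyde carbon (CHOH, both epimers) and the (E)-vinyl carbon | OC1/C=C/C[C@H](C)C[C@H](OC(C)=O)C2=C(C)[C@@H]3[C@H]1CC[C@]3(C)[C@@H](OC(C)=O)[C@@H]2O[Si](C)(C)C(C)(C)C | intermediate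
31 | tricyclic enone (ketone conjugated with the E-alkene) | O=C1/C=C/C[C@H](C)C[C@H](OC(C)=O)C2=C(C)[C@@H]3[C@H]1CC[C@]3(C)[C@@H](OC(C)=O)[C@@H]2O[Si](C)(C)C(C)(C)C | intermediate
32 | tert-butyldimethylsilyl ether of the target | C=C1/C=C/C[C@H](C)C[C@H](OC(C)=O)C2=C(C)[C@@H]3[C@H]1CC[C@]3(C)[C@@H](OC(C)=O)[C@@H]2O[Si](C)(C)C(C)(C)C | intermediate
33 | CNP0323842.1 | C=C1/C=C/C[C@H](C)C[C@H](OC(C)=O)C2=C(C)[C@@H]3[C@H]1CC[C@]3(C)[C@@H](OC(C)=O)[C@@H]2O | target

**Step count and risks**

Total steps: 27. Longest linear sequence: 25 (steps 1–15 and 18–27, from quinic acid).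

Steps most likely to fail:

1. Step 10. The primary radical may add to the unactivated alkyne more slowly than it is lost by reduction and protonation, which would drain the catalyst. Fallback with a different two-carbon partner and a redox detour: setting out from 10, the same SmI2/Sm system is run with methyl propiolate, which alkyl radicals take up much faster, to give the unsaturated keto ester F1. Hydrogenation (H2, 10% Pd/C, EtOAc) from the convex face should give the saturated keto ester F2. LiAlH4 (THF, 0 °C) reduces ester and ketone to the diol F3, and TBDPSCl/imidazole silylates the primary hydroxyl to give the hydroxy silyl ether F4. DMP oxidation comes back to the route at 13.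

2. Step 24. Ring closure across the concave face may be slower than intermolecular coupling or loss of the iodide. Fallback by nickel-catalysed reductive alkyne–aldehyde macrocyclization: setting out from 25, TBAF/AcOH gives the alkynol F5 and DMP gives the alkynal F6. Ni(cod)2 (20 mol %), IMes·HCl, KOtBu and Et3SiH in THF at 0.005 M should close the ring through an oxanickelacycle on zerovalent nickel, with C–C bond formation at the terminal alkyne carbon, to give the macrocyclic (E)-allylic triethylsilyl ether F7. PPTS in MeOH removes the triethylsilyl group and comes back at 30.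

3. Step 18. Facial selectivity in the Grignard addition to the enal may be poor. Fallback by reagent control: setting out from the epimer mixture of 23, MnO2 (CH2Cl2) oxidizes only the allylic carbinol to the enone F8. (R)-Me-CBS oxazaborolidine with BH3·SMe2 (alkenyl as the large group) should then give the (S)-carbinol, which is 23 again.

**Further compounds**

F1 | step 10 | BDA-protected methyl 4,5-dihydroxy-6-methyl-2-oxobicyclo[4.3.0]non-8-ene-9-carboxylate, cis-fused | C1C(=O)[C@@H]2C(C(=O)OC)=CC[C@]2(C)[C@H]3O[C@](C)(OC)[C@@](C)(OC)O[C@H]13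
F2 | step 10 | the 8,9-dihydro keto ester, ester cis to C2 | C1C(=O)[C@@H]2[C@H](C(=O)OC)CC[C@]2(C)[C@H]3O[C@](C)(OC)[C@@](C)(OC)O[C@H]13
F3 | step 10 | diol from F2 (ring carbinol epimers; 9-CH2OH) | C1C(O)[C@@H]2[C@H](CO)CC[C@]2(C)[C@H]3O[C@](C)(OC)[C@@](C)(OC)O[C@H]13
F4 | step 10 | primary TBDPS ether of F3 | C1C(O)[C@@H]2[C@H](CO[Si](c4ccccc4)(c5ccccc5)C(C)(C)C)CC[C@]2(C)[C@H]3O[C@](C)(OC)[C@@](C)(OC)O[C@H]13
F5 | step 24 | primary alcohol from 25 (terminal alkyne kept) | C#CC[C@H](C)C[C@H](OC(C)=O)C1=C(C)[C@@H]2[C@H](CO)CC[C@]2(C)[C@@H](OC(C)=O)[C@@H]1O[Si](C)(C)C(C)(C)C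
F6 | step 24 | alkynal from F5 | C#CC[C@H](C)C[C@H](OC(C)=O)C1=C(C)[C@@H]2[C@H](C=O)CC[C@]2(C)[C@@H](OC(C)=O)[C@@H]1O[Si](C)(C)C(C)(C)C
F7 | step 24 | triethylsilyl ether of 30 | CC[Si](CC)(CC)OC1/C=C/C[C@H](C)C[C@H](OC(C)=O)C2=C(C)[C@@H]3[C@H]1CC[C@]3(C)[C@@H](OC(C)=O)[C@@H]2O[Si](C)(C)C(C)(C)C
F8 | step 18 | enone from 23 (chain carbinol oxidized to the ketone) | C[Si](C)(C)C#CC[C@H](C)CC(=O)C1=C(C)[C@@H]2[C@H](CO[Si](c4ccccc4)(c5ccccc5)C(C)(C)C)CC[C@]2(C)[C@@H](O)[C@@H]1O[Si](C)(C)C(C)(C)C
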